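Each cyclohexene ring (C1 bears the diene, C2 is the vinylic CH, C3 the quaternary carbon, C4 the carbinol) holds its C4 oxygen and C1 exocyclic carbon 1,4 across the ring: the retron of a bridged lactone. An inverse-electron-demand Diels–Alder reaction of methyl 2-oxo-2H-pyran-3-carboxylate with the geometrically pure (Z)-benzyl enol ether of 2,6-dimethylhept-5-enal forms the C1–C2 and C3–C4 bonds in one operation and sets both stereocentres; the lactone oxygen becomes the hydroxyl, its carbonyl the exocyclic carbon. Decarboxylative loss of benzyl alcohol unveils the C1=C2 alkene; Shi epoxidation, Takai olefinations and a Suzuki coupling join two halves.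

Key step: step 3

Assumption: the BINOL titanium Lewis acid is taken as whichever enantiomer leaves open the face of the chelated pyrone that leads to 8.

Step 1
Reactants: 1 5-bromo-2-methylpent-2-ene; 2 propyne
Product: 5 (Z)-1-iodo-2,6-dimethylhepta-1,5-diene, via homoprenylmagnesium bromide 3 (not isolated), via alkenylcopper 4 (not isolated)
Conditions: Mg, THF, 40 °C; CuBr·SMe2 (1 equiv), Et2O/Me2S, −45 °C; propyne (excess), −25 °C; I2, −50 to 0 °C
Reagents that add atoms: iodine, II
Why: Normant syn-carbocupration of the terminal alkyne puts the homoprenyl group on the internal carbon and copper on the terminal carbon, cis to each other, and iodinolysis with retention should give the Z iodide (iodine cis to homoprenyl).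

Step 2
Reactants: 5 (Z)-1-iodo-2,6-dimethylhepta-1,5-diene
Product: 6 (Z)-1-(benzyloxy)-2,6-dimethylhepta-1,5-diene
Conditions: BnOH (1.5 equiv), CuI (10 mol%), 3,4,7,8-tetramethyl-1,10-phenanthroline (20 mol%), Cs2CO3, toluene, 80 °C
Reagents that add atoms: benzyl alcohol, OCc1ccccc1
Why: Copper-catalysed Ullmann-type C–O coupling of alkenyl iodides with alcohols proceeds with retention of alkene geometry, so the enol ether should keep oxygen cis to the homoprenyl group.

Step 3
Reactants: 6 (Z)-1-(benzyloxy)-2,6-dimethylhepta-1,5-diene; 7 methyl 2-oxo-2H-pyran-3-carboxylate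
Product: 8 methyl (1S,4R,7R,8R)-8-(benzyloxy)-7-methyl-7-(4-methylpent-3-enyl)-3-oxo-2-oxabicyclo[2.2.2]oct-5-ene-4-carboxylate (benzyloxy and homoprenyl endo, that is syn to the C5=C6 bridge; C7 methyl syn to the lactone bridge)
Conditions: 1,1'-bi-2-naphthol (22 mol%, enantiomer giving 8), TiCl2(OiPr)2 (20 mol%), 4 Å molecular sieves, toluene/CH2Cl2, −30 °C; 6 in slight excess
Reagents that add atoms: none
Why: The chiral titanium Lewis acid chelates the lactone and ester carbonyls of 7 and lowers its LUMO, so the electron-rich enol ether adds in an asynchronous, concerted [4+2] cycloaddition in which its nucleophilic disubstituted carbon bonds to pyrone C6 (the vinylogous acceptor terminus; this is the carbinol-to-quaternary ring bond) and its oxygen-bearing carbon bonds to pyrone C3 (the bond that later becomes the ring C=C). The closest known reaction is the BINOL–titanium- or BINOL–ytterbium-catalysed inverse-electron-demand Diels–Alder reaction of this pyrone with simple vinyl ethers. The six-membered carbocycle closes by suprafacial–suprafacial [4+2] cycloaddition across the pyrone diene, which leaves the lactone as the two-atom bridge of a 2-oxabicyclo[2.2.2]octene. The bridgehead carbinol carbon is set by the pyrone face that the BINOL ligand leaves open, and the quaternary carbon by the Z geometry of 6 together with the endo orientation of the benzyloxy group, which places homoprenyl endo and methyl syn to the lactone oxygen, that is cis to the future hydroxyl. The benzyloxy-bearing carbon and the ester-bearing bridgehead are formed selectively as well but lose their stereogenicity in step 5. The step needs regio-, endo- and facial selectivity and must outrun loss of CO2: the polarised chelated pyrone should secure the first, secondary interaction of the ether oxygen with the diene the second, the ligand the third and the low temperature the last.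

Step 4
Reactants: 8 bicyclic lactone
Product: 9 methyl (1S,4R,7R,8R)-8-(benzyloxy)-7-methyl-7-(4-methylpent-3-enyl)-3-oxo-2-oxabicyclo[2.2.2]octane-4-carboxylate
Conditions: 2-nitrobenzenesulfonylhydrazide, Et3N, CH2Cl2, 23 °C
Reagents that add atoms: none
Why: Diimide released in the flask should reduce the strained cis-disubstituted bridge alkene by syn hydrogen transfer far faster than the trisubstituted side-chain alkene (diimide reduction), leaves benzyl ether, ester and lactone untouched, changes no stereocenter and removes the possibility of CO2 extrusion.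

Step 5
Reactants: 9 saturated bicyclic lactone
Product: 11 methyl (3S,4S)-4-hydroxy-3-methyl-3-(4-methylpent-3-enyl)cyclohex-1-ene-1-carboxylate, via lithium carboxylate 10 (not isolated)
Conditions: LiOH·H2O (1.05 equiv), THF/H2O, 0 °C; concentrate; DMSO, DBU (0.2 equiv), 130 °C
Reagents that add atoms: none
Why: Hydroxide should open the strained bridged lactone in preference to the neopentyl methyl ester, and the resulting malonate half-ester carboxylate should lose CO2 on heating in DMSO (the carbanion stage of a Krapcho dealkoxycarbonylation) to an ester enolate that expels the β-benzyloxide (E1cB), which puts the alkene regiospecifically at C1=C2 and leaves the C3 and C4 stereocenters untouched.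

Step 6
Reactants: 11 hydroxy enoate
Product: 12 methyl (3S,4S)-3-{2-[(2R)-3,3-dimethyloxiran-2-yl]ethyl}-4-hydroxy-3-methylcyclohex-1-ene-1-carboxylate
Conditions: D-fructose-derived ketone catalyst 1,2:4,5-di-O-isopropylidene-β-D-erythro-2,3-hexodiulo-2,6-pyranose (30 mol%), Oxone (2KHSO5·KHSO4·K2SO4), K2CO3, Bu4NHSO4, Na2B4O7/Na2EDTA buffer, MeCN/dimethoxymethane, 0 °C
Reagents that add atoms: Oxone (potassium peroxymonosulfate), [K+].[O-]S(=O)(=O)OO
Why: In the Shi epoxidation the chiral dioxirane should attack the electron-rich trisubstituted side-chain alkene through a spiro transition state that gives the (R)-epoxide under catalyst control, while the electron-poor enoate alkene and the secondary alcohol do not react.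

Step 7
Reactants: 12 epoxy hydroxy enoate
Product: 13 (1S,2S)-2-{2-[(2R)-3,3-dimethyloxiran-2-yl]ethyl}-4-(hydroxymethyl)-2-methylcyclohex-3-en-1-ol
Conditions: i-Bu2AlH (3.5 equiv), CH2Cl2, −78 °C; aqueous Rochelle salt
Reagents that add atoms: none
Why: DIBAL-H should reduce the conjugated methyl ester in the 1,2-sense to the primary allylic alcohol at −78 °C, where the trisubstituted epoxide and the ring alkene are inert and no stereocenter is touched (hydride reduction of an ester).

Step 8
Reactants: 13 epoxy diol
Product: 14 (3S,4S)-3-{2-[(2R)-3,3-dimethyloxiran-2-yl]ethyl}-4-hydroxy-3-methylcyclohex-1-ene-1-carbaldehyde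
Conditions: activated MnO2 (excess), CH2Cl2, 23 °C
Reagents that add atoms: none
Why: Activated MnO2 oxidises allylic alcohols selectively, so only the primary allylic hydroxyl should be converted into the enal while the saturated secondary carbinol and the epoxide stay as they are.

Step 9
Reactants: 14 epoxy hydroxy enal
Product: 15 (1S,2S)-2-{2-[(2R)-3,3-dimethyloxiran-2-yl]ethyl}-4-[(E)-2-iodoethenyl]-2-methylcyclohex-3-en-1-ol
Conditions: CrCl2 (6 equiv), CHI3 (2 equiv), THF/1,4-dioxane, 0 to 23 °C
Reagents that add atoms: iodoform, IC(I)I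
Why: In the Takai iodo-olefination the geminal dichromium carbenoid from CHI3 and CrCl2 adds to the aldehyde and eliminates to the (E)-alkenyl iodide, and the mild chromium reagent should tolerate the free hydroxyl and the epoxide.

Step 10
Reactants: 14 epoxy hydroxy enal
Product: 16 (1S,2S)-2-{2-[(2R)-3,3-dimethyloxiran-2-yl]ethyl}-2-methyl-4-[(E)-2-(4,4,5,5-tetramethyl-1,3,2-dioxaborolan-2-yl)ethenyl]cyclohex-3-en-1-ol
Conditions: CrCl2 (8 equiv), Cl2CHBpin (2 equiv), LiI (4 equiv), THF, 23 °C
Reagents that add atoms: 2-(dichloromethyl)-4,4,5,5-tetramethyl-1,3,2-dioxaborolane, ClC(Cl)B1OC(C)(C)C(C)(C)O1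
Why: In the boron variant of the Takai olefination the boryl-substituted geminal dichromium species should convert the aldehyde into the (E)-alkenyl pinacolboronate by the same stereochemical course as in step 9.

Step 11
Reactants: 15 dienyl iodide; 16 dienyl boronate
Product: 17 (1S,1'S,2S,2'S)-4,4'-[(1E,3E)-buta-1,3-diene-1,4-diyl]bis(2-{2-[(2R)-3,3-dimethyloxiran-2-yl]ethyl}-2-methylcyclohex-3-en-1-ol), the target
Conditions: PdCl2(dppf) (5 mol%), K3PO4 (3 equiv), THF/H2O, degassed, dark, 23 °C
Reagents that add atoms: none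
Why: Suzuki–Miyaura coupling of an alkenyl iodide with an alkenyl boronate proceeds with retention at both alkenes, so the two E units should give the (E,E)-butadiene link under mild aqueous base that spares the epoxides and the free hydroxyls, and no stereocenter is touched.

Compound list
1 | 5-bromo-2-methylpent-2-ene | CC(C)=CCCBr | starting material
2 | propyne | CC#C | starting material
3 | (4-methylpent-3-enyl)magnesium bromide (homoprenylmagnesium bromide, formed in the flask) | CC(C)=CCC[Mg]Br | intermediate
4 | [(Z)-2,6-dimethylhepta-1,5-dienyl]copper, as its MgBr2 complex (formed in the flask) | [Cu]/C=C(/C)CCC=C(C)C | intermediate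
5 | (Z)-1-iodo-2,6-dimethylhepta-1,5-diene | I/C=C(/C)CCC=C(C)C | intermediate
6 | (Z)-1-(benzyloxy)-2,6-dimethylhepta-1,5-diene | c1ccccc1CO/C=C(/C)CCC=C(C)C | intermediate
7 | methyl 2-oxo-2H-pyran-3-carboxylate | COC(=O)C1=CC=COC1=O | starting material
8 | methyl (1S,4R,7R,8R)-8-(benzyloxy)-7-methyl-7-(4-methylpent-3-enyl)-3-oxo-2-oxabicyclo[2.2.2]oct-5-ene-4-carboxylate | CC(C)=CCC[C@@]1(C)[C@@H](OCc2ccccc2)[C@@]3(C(=O)OC)C=C[C@@H]1OC3=O | intermediate
9 | methyl (1S,4R,7R,8R)-8-(benzyloxy)-7-methyl-7-(4-methylpent-3-enyl)-3-oxo-2-oxabicyclo[2.2.2]octane-4-carboxylate | CC(C)=CCC[C@@]1(C)[C@@H](OCc2ccccc2)[C@@]3(C(=O)OC)CC[C@@H]1OC3=O | intermediate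
10 | lithium (1S,2R,3R,4S)-2-(benzyloxy)-4-hydroxy-1-(methoxycarbonyl)-3-methyl-3-(4-methylpent-3-enyl)cyclohexane-1-carboxylate (carboxylate cis to the hydroxyl; formed in the flask) | CC(C)=CCC[C@@]1(C)[C@@H](OCc2ccccc2)[C@@](C([O-])=O)(C(=O)OC)CC[C@@H]1O.[Li+] | intermediate
11 | methyl (3S,4S)-4-hydroxy-3-methyl-3-(4-methylpent-3-enyl)cyclohex-1-ene-1-carboxylate | CC(C)=CCC[C@@]1(C)C=C(C(=O)OC)CC[C@@H]1O | intermediate
12 | methyl (3S,4S)-3-{2-[(2R)-3,3-dimethyloxiran-2-yl]ethyl}-4-hydroxy-3-methylcyclohex-1-ene-1-carboxylate | CC1(C)O[C@@H]1CC[C@@]1(C)C=C(C(=O)OC)CC[C@@H]1O | intermediate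
13 | (1S,2S)-2-{2-[(2R)-3,3-dimethyloxiran-2-yl]ethyl}-4-(hydroxymethyl)-2-methylcyclohex-3-en-1-ol | CC1(C)O[C@@H]1CC[C@@]1(C)C=C(CO)CC[C@@H]1O | intermediate
14 | (3S,4S)-3-{2-[(2R)-3,3-dimethyloxiran-2-yl]ethyl}-4-hydroxy-3-methylcyclohex-1-ene-1-carbaldehyde | CC1(C)O[C@@H]1CC[C@@]1(C)C=C(C=O)CC[C@@H]1O | intermediate
15 | (1S,2S)-2-{2-[(2R)-3,3-dimethyloxiran-2-yl]ethyl}-4-[(E)-2-iodoethenyl]-2-methylcyclohex-3-en-1-ol | CC1(C)O[C@@H]1CC[C@@]1(C)C=C(/C=C/I)CC[C@@H]1O | intermediate
16 | (1S,2S)-2-{2-[(2R)-3,3-dimethyloxiran-2-yl]ethyl}-2-methyl-4-[(E)-2-(4,4,5,5-tetramethyl-1,3,2-dioxaborolan-2-yl)ethenyl]cyclohex-3-en-1-ol | CC1(C)O[C@@H]1CC[C@@]1(C)C=C(/C=C/B2OC(C)(C)C(C)(C)O2)CC[C@@H]1O | intermediate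
17 | (1S,1'S,2S,2'S)-4,4'-[(1E,3E)-buta-1,3-diene-1,4-diyl]bis(2-{2-[(2R)-3,3-dimethyloxiran-2-yl]ethyl}-2-methylcyclohex-3-en-1-ol) | CC1(C)O[C@@H]1CC[C@@]1(C)C=C(/C=C/C=C/C2=C[C@](C)(CC[C@H]3OC3(C)C)[C@@H](O)CC2)CC[C@@H]1O | target

Total step count: 11. Longest linear sequence: 10 steps (steps 1 to 9, then step 11; step 10 is a one-step branch from 14).

Steps most likely to fail

Step 3. The hindered trisubstituted enol ether may add stepwise through a zwitterion, which would erode the transfer of alkene geometry to the quaternary carbon, or the catalyst may discriminate the two pyrone faces poorly. The fallback moves stereocontrol from the catalyst to a removable auxiliary whose diastereomers can be separated. It sets out from 5: copper-catalysed coupling as in step 2, but with 1-phenylethanol (the matched enantiomer of the alcohol, the one leading to 11, is used), should give (Z)-2,6-dimethyl-1-(1-phenylethoxy)hepta-1,5-diene F1. Cycloaddition with 7 under an achiral Lewis acid (Yb(OTf)3, CH2Cl2, −20 °C) should give the auxiliary-bearing bicyclic lactone F2, which is purified from its diastereomers by chromatography or crystallisation. Diimide reduction as in step 4 should give the saturated lactone F3, and the conditions of step 5 expel the auxiliary alkoxide and bring the sequence back at 11.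

Step 5. The free hydroxyl may re-lactonise onto the remaining ester before the carboxylate decarboxylates, or the β-elimination may stay incomplete at 130 °C. The fallback separates the events and masks the alcohol. It sets out from 9: methanolysis (NaOMe, MeOH, 0 °C) should give the dimethyl hydroxy diester F4, acetylation (Ac2O, pyridine, DMAP) its acetate F5, and a Krapcho dealkoxycarbonylation (LiCl, H2O, DMSO, 150 °C) with loss of benzyl alcohol the acetoxy enoate F6. Mild methanolysis of the acetate (K2CO3, MeOH, 0 °C) comes back at 11.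

Step 9. Lewis-acidic chromium salts may open the trisubstituted epoxide, or the olefination may give E/Z mixtures; the same holds for step 10. The fallback replaces the chromium carbenoid by an alkyne hydrometalation. It sets out from 14: homologation with the Ohira–Bestmann reagent (dimethyl (1-diazo-2-oxopropyl)phosphonate, K2CO3, MeOH) should give the enyne F7. Syn hydrozirconation with Cp2Zr(H)Cl (THF, 0 °C, one extra equivalent for the hydroxyl) and iodinolysis with I2 comes back at 15. If step 10 fails as well, copper-catalysed borylation of the same enyne (B2pin2, CuCl, Xantphos, NaOtBu, MeOH) leads to 16.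

Further compounds
F1 | step 3 | (Z)-2,6-dimethyl-1-(1-phenylethoxy)hepta-1,5-diene (one enantiomer; hand of the auxiliary not drawn in F1 to F3) | CC(O/C=C(/C)CCC=C(C)C)c1ccccc1
F2 | step 3 | methyl (1S,4R,7R,8R)-7-methyl-7-(4-methylpent-3-enyl)-3-oxo-8-(1-phenylethoxy)-2-oxabicyclo[2.2.2]oct-5-ene-4-carboxylate | CC(C)=CCC[C@@]1(C)[C@@H](OC(C)c2ccccc2)[C@@]3(C(=O)OC)C=C[C@@H]1OC3=O
F3 | step 3 | methyl (1S,4R,7R,8R)-7-methyl-7-(4-methylpent-3-enyl)-3-oxo-8-(1-phenylethoxy)-2-oxabicyclo[2.2.2]octane-4-carboxylate | CC(C)=CCC[C@@]1(C)[C@@H](OC(C)c2ccccc2)[C@@]3(C(=O)OC)CC[C@@H]1OC3=O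
F4 | step 5 | dimethyl (2R,3R,4S)-2-(benzyloxy)-4-hydroxy-3-methyl-3-(4-methylpent-3-enyl)cyclohexane-1,1-dicarboxylate | CC(C)=CCC[C@@]1(C)[C@@H](OCc2ccccc2)C(C(=O)OC)(C(=O)OC)CC[C@@H]1O
F5 | step 5 | dimethyl (2R,3R,4S)-4-acetoxy-2-(benzyloxy)-3-methyl-3-(4-methylpent-3-enyl)cyclohexane-1,1-dicarboxylate | CC(C)=CCC[C@@]1(C)[C@@H](OCc2ccccc2)C(C(=O)OC)(C(=O)OC)CC[C@@H]1OC(C)=O
F6 | step 5 | methyl (3S,4S)-4-acetoxy-3-methyl-3-(4-methylpent-3-enyl)cyclohex-1-ene-1-carboxylate | CC(C)=CCC[C@@]1(C)C=C(C(=O)OC)CC[C@@H]1OC(C)=O
F7 | step 9 | (1S,2S)-2-{2-[(2R)-3,3-dimethyloxiran-2-yl]ethyl}-4-ethynyl-2-methylcyclohex-3-en-1-ol | CC1(C)O[C@@H]1CC[C@@]1(C)C=C(C#C)CC[C@@H]1O
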